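A direct plan would assemble the whole chain in open form and install the 3,4-epoxide by asymmetric epoxidation of an acyclic allylic alcohol. It would close the ten-membered ring last, by Ni/Cr-mediated addition of the C9 (E)-vinyl iodide to the C8 aldehyde of A1, giving carbinol A2.
Its weakest step would be that end-to-end closure. It would have to force an E-cyclodecene shut at millimolar dilution with a large excess of chromium. The substrate would be a β-acetoxy-α-branched aldehyde that epimerises and eliminates easily, and C8 would be left uncontrolled.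
Second would be the repair of C8: oxidation of A2 to enone A3, then re-reduction by a ketoreductase still to be found for a greasy macrocycle. That would spend two redox steps on one stereocentre and would rest on a screening result.
Third would be the protecting-group traffic. About ten steps would go into carrying two aldol stereocentres into a phosphonolactone. The last two steps (acid fluoride to epoxy alcohol A4, then oxidation) would risk acetate migration and epoxide opening on the most precious material.

**Plan of the new route**
Numbering: C8(OAc)–C9=C10(Me)–C1–C2–C3(–O–)C4(C15HO)–C5–C6(OAc)–C7(iPr)–C8.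
Feature used: without the epoxide oxygen the ring is an (E,Z)-cyclodeca-1,5-diene (C9=C10–C1–C2–C3=C4). Its alkenes are joined by a two-carbon bridge (C1–C2) and a four-carbon bridge (C5–C8). It is therefore the formal metathesis product of a cyclohexene (C4=C9) and 1-methylcyclobutene (C3=C10). C15 lies γ to O6, so a γ-lactone can trap the opened ring.
Cuts: the epoxide O is removed last. C9=C10 and C3=C4 trace back to σ-bonds C9–C10 and C3–C4 (made by light), with C4–C9 and C3–C10 broken by heat. The six-ring traces back to C8–C9, C4=C5 and C6–C7.
Ring order: cyclohexene, then two cyclobutanes (a 6-4-4 ladder), then the ten-membered ring plus a temporary γ-lactone in one operation, then the oxirane.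
Why the weak steps vanish: there is no end-to-end closure, and both alkene geometries follow from the ladder topology. C8 is set on a rigid six-ring by internal hydride delivery. One protecting group is used, and the last step only adds oxygen.

Key step: step 9

Assumption: the target is taken as drawn, (3R,4S,6R,7S,8R) in the numbering above. Both enantiomers of the two organocatalysts are available, and their sense of induction is assigned by analogy with simpler substrates.

Step 1
Reactants: 1 isobutyraldehyde; 2 nitromethane
Product: 3 (E)-3-methyl-1-nitrobut-1-ene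
Conditions: piperidine (10 mol %), 4 Å MS, PhMe, reflux
Reagents that add atoms: none
Why: Henry condensation with in situ dehydration under amine catalysis and water removal gives the conjugated nitroalkene, whose E isomer is strongly favoured.

Step 2
Reactants: 3 (E)-3-methyl-1-nitrobut-1-ene; 4 (tert-butyldimethylsilyloxy)acetaldehyde
Product: 5 (2S,3R)-2-(TBSO)-4-methyl-3-(nitromethyl)pentanal (C5 aldehyde, C6–OTBS, C7–iPr, C8H2NO2; syn)
Conditions: (R)-α,α-diphenylprolinol TMS ether (10 mol %), ClCH2CO2H (20 mol %), CH2Cl2, rt
Reagents that add atoms: none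
Why: In this enamine-catalysed asymmetric Michael addition the E-enamine, shielded on one face by the diarylsilyloxymethyl group, adds through an acyclic synclinal transition state to give the syn adduct, which sets C6 and C7 under catalyst control.

Step 3
Reactants: 5 nitro aldehyde; 6 ethyl 2-(diethoxyphosphoryl)acrylate
Product: 8 ethyl (3R,4R)-3-(TBSO)-4-isopropyl-5-nitrocyclohex-1-ene-1-carboxylate (epimers at the nitro carbon C8), via open-chain nitro phosphonate aldehyde 7 (not isolated)
Conditions: Cs2CO3, CH2Cl2, 0 °C; then EtOH, rt
Reagents that add atoms: none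
Why: In a domino nitro-Michael/intramolecular Horner–Wadsworth–Emmons reaction the nitronate C8 adds to the vinylphosphonate (C8–C9) and the phosphonate carbanion C4 olefinates the C5 aldehyde; C6 and C7 are untouched and the C8 epimers are irrelevant.

Step 4
Reactants: 8 nitrocyclohexene ester
Product: 10 ethyl (4S,5R)-5-(TBSO)-4-isopropyl-3-oxocyclohex-1-ene-1-carboxylate (C8 ketone, C4=C9), via β,γ-unsaturated ketone 9 (not isolated)
Conditions: KOt-Bu (1.05 equiv), THF, –78 °C; dimethyldioxirane (acetone soln), –78→0 °C; then DABCO (10 mol %), CH2Cl2, rt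
Reagents that add atoms: dimethyldioxirane (CC1(C)OO1)
Why: An oxidative Nef reaction of the nitronate gives the ketone, and an amine-catalysed prototropic shift moves the alkene from C4=C5 to C4=C9, where it is conjugated with both carbonyls, while C7 (now α to the ketone) rests in its more stable and required arrangement trans to O6.

Step 5
Reactants: 11 methylenecyclobutane
Product: 12 1-methylcyclobutene
Conditions: KOt-Bu (cat.), DMSO, rt; product distilled out
Reagents that add atoms: none
Why: Base-catalysed prototropic isomerisation equilibrates the exocyclic alkene to the favoured, more substituted endocyclic alkene, which is removed by distillation.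

Step 6
Reactants: 10 enone ester; 12 1-methylcyclobutene
Product: 13 ethyl 9-(TBSO)-8-isopropyl-5-methyl-7-oxotricyclo[4.4.0.0^2,5]decane-1-carboxylate (6-4-4 ladder with new bonds C3–C4 and C9–C10, cis,anti,cis, cyclobutane on the ring face opposite O6)
Conditions: hν (365 nm LED or Pyrex-filtered Hg lamp), 12 (8 equiv), CH2Cl2, –30 °C
Reagents that add atoms: none
Why: In this enone–alkene [2+2] photocycloaddition through the enone triplet, the unhindered cyclobutene CH (C3) bonds to the β-carbon C4 and the tertiary/α-keto diradical closes C9–C10, the orientation that avoids adjacent quaternary carbons (as known for 3-substituted cyclohexenones with this alkene); attack anti to O6 should dominate, the minor facial isomer is removed by chromatography, and all four new centres are erased in step 9.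

Step 7
Reactants: 13 ladder keto ester
Product: 14 ladder β-hydroxy keto ester (free O6–H)
Conditions: HF·pyridine, pyridine, THF, 0 °C→rt
Reagents that add atoms: none
Why: Buffered acid fluoride cleaves the secondary TBS ether without the retro-aldol or β-elimination that basic fluoride could trigger in a β-hydroxy ketone.

Step 8
Reactants: 14 ladder β-hydroxy keto ester
Product: 15 ladder 6,8-diol ester (O8 trans to O6 and cis to iPr on the six-ring; C8 as in the target)
Conditions: Me4NBH(OAc)3 (5 equiv), MeCN/AcOH 1:1, –20 °C
Reagents that add atoms: none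
Why: In this Evans–Saksena reduction the borohydride exchanges onto O6 and delivers hydride internally to the same face of C8=O, which is also the face away from the cyclobutane and the isopropyl group, so both effects give the 1,3-anti diol.

Step 9
Reactants: 15 ladder 6,8-diol ester
Product: 17 ten-membered 6,15-olide (α-alkylidene-γ-lactone C15(=O)–O6; 8-OH; C9=C10 E; C3=C4 with C2 cis to C5 and trans to C15; C6, C7, C8 as in the target), via (E,Z)-cyclodecadiene diol ester 16 (not isolated)
Conditions: o-xylene (0.01 M, degassed), 2-pyridone (10 mol %), BHT, base-washed sealed tube, 195 °C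
Reagents that add atoms: none
Why: Heating breaks the most strained bond of the bicyclo[2.2.0]hexane, C3–C10, and the resulting cyclohexane-1,4-diyl relaxes to a chair and cleaves C4–C9, so both four-membered rings are spent in a formal retro-[2+2] (the thermal half of a photo-thermal olefin metathesis; the closest known reaction type is the thermolysis of tricyclo[4.4.0.0^2,5]decane photoadducts to cyclodeca-1,5-dienes). The ten-membered ring is not closed end to end but uncovered by ring expansion (6+4→10), and the γ-lactone then closes by 5-exo-trig acyl substitution of O6 on C15 with loss of ethanol. No stereocentre is made: C3, C4, C9 and C10 become sp2 and C6, C7 and C8 are spectators. A cis-fused ladder can only give an E,Z-diene, and of the two chair diyls the one with C8 and CO2Et equatorial (only C5 and H9 axial) is favoured, which places C8 trans to C1 (E-C9=C10) and C5 cis to C2 (C15 trans to C2), also the more stable enoate geometry. The selectivity needed is against Cope rearrangement of 16 to the cis-divinylcyclohexane (re-forming C4–C9, breaking C1–C2): that isomer loses the C3=C4/C15 conjugation, only 16 can lactonise without forcing the isopropyl group axial, and loss of ethanol makes the trap irreversible. The Cope isomer of 17 itself would be a strained bridged lactone, so 17 should be the thermodynamic sink of the manifold.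

Step 10
Reactants: 17 ten-membered hydroxy lactone
Product: 18 6,8-dihydroxy C15 N-methoxy-N-methylamide (both alkene geometries unchanged)
Conditions: MeNH(OMe)·HCl, AlMe3 (4 equiv each), CH2Cl2, 0 °C→rt; Rochelle salt
Reagents that add atoms: N,O-dimethylhydroxylamine hydrochloride (CNOC.Cl)
Why: Weinreb aminolysis with the aluminium amide opens the lactone at C15–O6, which frees O6–H and leaves C15 at a level that can be taken to the aldehyde after acetylation, so no γ-hydroxy aldehyde/lactol ever forms.

Step 11
Reactants: 18 dihydroxy Weinreb amide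
Product: 19 6,8-diacetoxy Weinreb amide
Conditions: Ac2O, pyridine, DMAP (cat.), CH2Cl2, 0 °C→rt (on crude 18)
Reagents that add atoms: acetic anhydride (CC(=O)OC(C)=O)
Why: O-acylation of both secondary alcohols proceeds with retention, and doing it at once forestalls relactonisation of the γ-hydroxy amide.

Step 12
Reactants: 19 diacetoxy Weinreb amide
Product: 20 (E)-enal 6,8-diacetate (C15HO on C4, C3=C4 and C9=C10 as in 17)
Conditions: Cp2Zr(H)Cl (2 equiv), THF, rt; then H2O/silica
Reagents that add atoms: none
Why: Reduction of the tertiary amide with Schwartz reagent stops at a stable zirconated hemiaminal that releases the aldehyde on work-up, a reaction type known to spare esters and trisubstituted alkenes.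

Step 13
Reactants: 20 enal diacetate
Product: 21 target
Conditions: 9-amino(9-deoxy)epi-cinchona primary amine (10 mol %), chiral phosphoric acid TRIP (matched pair, 10 mol %), 50 % aq H2O2 (1.5 equiv), THF, 35 °C
Reagents that add atoms: hydrogen peroxide (OO)
Why: In this iminium-catalysed Weitz–Scheffer epoxidation of an α-branched enal only the electron-poor C3=C4 reacts, the ring prevents C3–C4 rotation in the enamine intermediate so C2 and C5 stay cis on the oxirane, and the chiral ion pair selects the face that gives 3R,4S.

**Compound list**
1 | isobutyraldehyde | CC(C)C=O | starting material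
2 | nitromethane | C[N+](=O)[O-] | starting material
3 | (E)-3-methyl-1-nitrobut-1-ene | CC(C)/C=C/[N+](=O)[O-] | intermediate
4 | (tert-butyldimethylsilyloxy)acetaldehyde | O=CCO[Si](C)(C)C(C)(C)C | starting material
5 | (2S,3R)-2-(TBSO)-4-methyl-3-(nitromethyl)pentanal | O=C[C@@H](O[Si](C)(C)C(C)(C)C)[C@@H](C[N+](=O)[O-])C(C)C | intermediate
6 | ethyl 2-(diethoxyphosphoryl)acrylate | C=C(C(=O)OCC)P(=O)(OCC)OCC | starting material
7 | open-chain nitro phosphonate aldehyde (C8, C4 undefined) | O=C[C@@H](O[Si](C)(C)C(C)(C)C)[C@@H](C(CC(C(=O)OCC)P(=O)(OCC)OCC)[N+](=O)[O-])C(C)C | intermediate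
8 | ethyl (3R,4R)-3-(TBSO)-4-isopropyl-5-nitrocyclohex-1-ene-1-carboxylate | CCOC(=O)C1=C[C@@H](O[Si](C)(C)C(C)(C)C)[C@@H](C([N+](=O)[O-])C1)C(C)C | intermediate
9 | ethyl (3R,4S)-3-(TBSO)-4-isopropyl-5-oxocyclohex-1-ene-1-carboxylate | CCOC(=O)C1=C[C@@H](O[Si](C)(C)C(C)(C)C)[C@@H](C(=O)C1)C(C)C | intermediate
10 | ethyl (4S,5R)-5-(TBSO)-4-isopropyl-3-oxocyclohex-1-ene-1-carboxylate | CCOC(=O)C1=CC(=O)[C@@H](C(C)C)[C@H](O[Si](C)(C)C(C)(C)C)C1 | intermediate
11 | methylenecyclobutane | C=C1CCC1 | starting material
12 | 1-methylcyclobutene | CC1=CCC1 | intermediate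
13 | ladder keto ester (cis,anti,cis) | CCOC(=O)[C@@]12C[C@@H](O[Si](C)(C)C(C)(C)C)[C@H](C(C)C)C(=O)[C@@H]1[C@@]3(C)CC[C@@H]23 | intermediate
14 | ladder β-hydroxy keto ester | CCOC(=O)[C@@]12C[C@@H](O)[C@H](C(C)C)C(=O)[C@@H]1[C@@]3(C)CC[C@@H]23 | intermediate
15 | ladder 6,8-diol ester | CCOC(=O)[C@@]12C[C@@H](O)[C@H](C(C)C)[C@H](O)[C@@H]1[C@@]3(C)CC[C@@H]23 | intermediate
16 | (E,Z)-cyclodecadiene 6,8-diol ethyl ester | CCOC(=O)/C1=C/CC/C(C)=C/[C@@H](O)[C@@H](C(C)C)[C@H](O)C1 | intermediate
17 | ten-membered 8-hydroxy-6,15-olide | O=C1O[C@@H]2C/C1=C\CC/C(C)=C/[C@@H](O)[C@H]2C(C)C | intermediate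
18 | 6,8-dihydroxy Weinreb amide | CON(C)C(=O)/C1=C/CC/C(C)=C/[C@@H](O)[C@@H](C(C)C)[C@H](O)C1 | intermediate
19 | 6,8-diacetoxy Weinreb amide | CON(C)C(=O)/C1=C/CC/C(C)=C/[C@@H](OC(C)=O)[C@@H](C(C)C)[C@H](OC(C)=O)C1 | intermediate
20 | enal 6,8-diacetate | O=C/C1=C/CC/C(C)=C/[C@@H](OC(C)=O)[C@@H](C(C)C)[C@H](OC(C)=O)C1 | intermediate
21 | target | CC(=O)O[C@@H]1/C=C(\C)CC[C@H]2O[C@@]2(C=O)C[C@@H](OC(C)=O)[C@@H]1C(C)C | target

**Totals**
Total steps: 13. Longest linear sequence: 12 (steps 1–4 and 6–13).

**Steps most likely to fail**

Step 9. The opened diene may drain by Cope rearrangement into the cis-divinylcyclohexane faster than O6 closes on C15, and long heating may erode material.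
- The fallback makes the lactone the precursor instead of the trap.
- From 15, saponification (LiOH, THF/H2O) would give the ladder dihydroxy acid F1.
- Yamaguchi lactonisation would engage O6, the only hydroxyl cis to the carboxyl, to give the bridged ladder lactone F2.
- The extra strain of F2 (axial isopropyl) should lower the opening temperature. Its thermolysis would give the lactone directly, returning to the route at 17.

Step 4. During the alkene shift the extended enolate may expel silanolate vinylogously, and the ring may aromatise.
- The fallback removes the alkene and reintroduces it by dehydrogenation.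
- From 9 (isolated after the oxidation, without amine), hydrogenation (H2, Pd/C, EtOAc) would give the saturated keto ester F3.
- Kinetic enolisation on the CH2 side (LDA, TMSCl, –78 °C) would give the silyl enol ether F4.
- Saegusa–Ito oxidation (Pd(OAc)2, MeCN) would install C4=C9, returning at 10.

Step 13. Facial selectivity may be poor, or dienamine formation may scramble the alkene.
- The fallback switches to a reagent-controlled epoxidation of an allylic alcohol.
- From 17, DIBAL-H would give the triol F5.
- 2,2-Dimethoxypropane/PPTS would tie O6 and O8 into the 6,8-acetonide allylic alcohol F6.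
- Sharpless asymmetric epoxidation (Ti(OiPr)4, D-(–)-DIPT, TBHP) would give the epoxy alcohol acetonide F7.
- Dess–Martin oxidation would give the epoxy aldehyde acetonide F8.
- Aqueous AcOH would give the epoxy aldehyde diol F9. Its lactol would need a trans-bridged ring and should not interfere.
- Ac2O/pyridine would then return to the route at 21.

**Further compounds**
F1 | step 9 | ladder dihydroxy acid | OC(=O)[C@@]12C[C@@H](O)[C@H](C(C)C)[C@H](O)[C@@H]1[C@@]3(C)CC[C@@H]23
F2 | step 9 | bridged ladder lactone (C15–O6) | O=C1O[C@@H]2C[C@]13[C@@H]4CC[C@]4(C)[C@H]3[C@@H](O)[C@H]2C(C)C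
F3 | step 4 | saturated keto ester (C4 undefined) | CCOC(=O)C1C[C@@H](O[Si](C)(C)C(C)(C)C)[C@@H](C(=O)C1)C(C)C
F4 | step 4 | C8=C9 trimethylsilyl enol ether | CCOC(=O)C1C[C@@H](O[Si](C)(C)C(C)(C)C)[C@@H](C(O[Si](C)(C)C)=C1)C(C)C
F5 | step 13 | 6,8,15-triol | OC/C1=C/CC/C(C)=C/[C@@H](O)[C@@H](C(C)C)[C@H](O)C1
F6 | step 13 | 6,8-acetonide allylic alcohol | OC/C1=C/CC/C(C)=C/[C@H]2OC(C)(C)O[C@H](C1)[C@@H]2C(C)C
F7 | step 13 | epoxy alcohol acetonide | CC1(C)O[C@@H]2/C=C(\C)CC[C@H]3O[C@@]3(CO)C[C@@H](O1)[C@@H]2C(C)C
F8 | step 13 | epoxy aldehyde acetonide | CC1(C)O[C@@H]2/C=C(\C)CC[C@H]3O[C@@]3(C=O)C[C@@H](O1)[C@@H]2C(C)C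
F9 | step 13 | epoxy aldehyde 6,8-diol | O[C@@H]1/C=C(\C)CC[C@H]2O[C@@]2(C=O)C[C@@H](O)[C@@H]1C(C)C
A1 | direct plan | open-chain epoxy aldehyde with C9 (E)-vinyl iodide, 6-OAc, 15-OTIPS | CC(C)[Si](C(C)C)(C(C)C)OC[C@@]1(C[C@@H](OC(C)=O)[C@H](C(C)C)C=O)O[C@@H]1CC/C(C)=C/I
A2 | direct plan | ten-membered C8 carbinol (C8 epimers), 15-OTIPS | OC1/C=C(\C)CC[C@H]2O[C@@]2(CO[Si](C(C)C)(C(C)C)C(C)C)C[C@@H](OC(C)=O)[C@@H]1C(C)C
A3 | direct plan | macrocyclic C8 enone, 15-OTIPS | O=C1/C=C(\C)CC[C@H]2O[C@@]2(CO[Si](C(C)C)(C(C)C)C(C)C)C[C@@H](OC(C)=O)[C@@H]1C(C)C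
A4 | direct plan | 6,8-diacetoxy-3,4-epoxy C15 primary alcohol | CC(=O)O[C@@H]1/C=C(\C)CC[C@H]2O[C@@]2(CO)C[C@@H](OC(C)=O)[C@@H]1C(C)C
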